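Locants used throughout: rings B and C are numbered as a hydrindane (C1 and C2 = the CH2–CH2 of ring C, C3 = C(OH)CH3, C3a, C4, C5 = spiro carbon, C6, C7 = C(OH)CH3, C7a); ring A is C1′ (= C5), C2′ (C=O), C3′ (diprenyl carbon), C4′ (C–OH), C5′ (acyl carbon), C6′ (C=O); β is the face of H-3a.
Ring A is cut last: gem-diprenylation at C3′, Claisen closure C3′–C2′ onto a lactone carbonyl, C-acylation C6′–C5′ of 5-methylhexane-2,4-dione; the spiro carbon is a malonate carbon whose two esters are told apart by a temporary γ-lactone between the β-axial ester and the 7β-oxygen.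
Ring C is cut at C1–C7a and C2–C3: a strain-release [3+2] of a siloxycyclopropyl ketone (latent γ-oxo enolate) with phenyl vinyl sulfone as the two-carbon unit; the sulfonyl group is removed afterwards.
Enabling feature: the oxygen-bearing carbons C3 (ring C) and C7 (ring B, a ketone in the precursor) are 1,4-related across the ring-fusion bond C3a–C7a, and the C1–C2 bridge joins C7a (α to C7) to C3 (γ to C7); a cyclopropane C3–C3a–C7a with the donor oxygen on C3 and the acceptor C7=O stores this pair and releases the C7a enolate and the C3 carbonyl together.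
Order of ring formation: ring B together with the fused cyclopropane (asymmetric intramolecular cyclopropanation), ring C (key step), temporary lactone, ring A.

Key step: step 7

Assumption: the sense of induction of the chiral copper catalyst in step 6 cannot be predicted with certainty; the ligand enantiomer that gives (1R,6S)-10 is meant and is written here as (S,S).

Step 1
Reactants: 1 dimethyl malonate; 2 methyl vinyl ketone
Product: 3 dimethyl 2-(3-oxobutyl)malonate
Conditions: NaOMe (cat.), MeOH, 0 °C to rt, 1 in excess
Reagents that add atoms: none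
Why: Base-catalysed Michael addition of the malonate to the enone should give the 1,5-dicarbonyl adduct; no stereocentre is formed.

Step 2
Reactants: 3 dimethyl 2-(3-oxobutyl)malonate; 4 allyl bromoacetate
Product: 5 dimethyl 2-(2-allyloxy-2-oxoethyl)-2-(3-oxobutyl)malonate
Conditions: NaH, THF, 0 °C; then 4, 0 °C to rt
Reagents that add atoms: none
Why: SN2 alkylation of the malonate anion (far more acidic than the ketone α-positions) by the α-bromo ester should create the quaternary carbon that becomes the spiro centre.

Step 3
Reactants: 5 dimethyl 2-(2-allyloxy-2-oxoethyl)-2-(3-oxobutyl)malonate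
Product: 6 dimethyl 2-(2-allyloxy-2-oxoethyl)-2-[(2Z)-3-(tert-butyldimethylsilyloxy)but-2-enyl]malonate
Conditions: TBSOTf, Et3N, CH2Cl2, 0 °C to rt
Reagents that add atoms: tert-butyldimethylsilyl triflate, CC(C)(C)[Si](C)(C)OS(=O)(=O)C(F)(F)F
Why: Silyl enol ether formation under equilibrating conditions should favour the more substituted, internal (Z) enol ether over the terminal one; the alkene geometry has no consequence later.

Step 4
Reactants: 6 the silyl enol ether allyl ester
Product: 7 (5Z)-6-(tert-butyldimethylsilyloxy)-3,3-bis(methoxycarbonyl)hept-5-enoic acid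
Conditions: Pd(PPh3)4 (cat.), pyrrolidine, THF, rt; pH 5 buffer work-up
Reagents that add atoms: none
Why: Tsuji–Trost deallylation with zerovalent palladium and an amine allyl acceptor should free the acid under neutral conditions that spare the silyl enol ether and the methyl esters.

Step 5
Reactants: 7 the hept-5-enoic acid
Product: 9 dimethyl 2-(3-diazo-2-oxopropyl)-2-[(2Z)-3-(tert-butyldimethylsilyloxy)but-2-enyl]malonate, via isobutyl carbonic mixed anhydride 8 (not isolated)
Conditions: i-BuOCOCl, N-methylmorpholine, THF, −15 °C; then CH2N2, Et2O, 0 °C to rt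
Reagents that add atoms: diazomethane, C=[N+]=[N-]; isobutyl chloroformate, CC(C)COC(Cl)=O (its atoms stay only in 8)
Why: Acylation of diazomethane by the mixed anhydride (the diazoketone stage of an Arndt–Eistert sequence) proceeds under base-buffered conditions that the silyl enol ether tolerates.

Step 6
Reactants: 9 the diazoketone
Product: 10 dimethyl (1R,6S,7S)-7-(tert-butyldimethylsilyloxy)-7-methyl-2-oxobicyclo[4.1.0]heptane-4,4-dicarboxylate
Conditions: (CuOTf)2·C6H6 (cat.), (S,S)-t-Bu-box (cat.), CH2Cl2, rt, slow addition of 9
Reagents that add atoms: none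
Why: Intramolecular cyclopropanation of the electron-rich silyl enol ether by the copper carbenoid should close ring B and the donor–acceptor cyclopropane in one event; the tether forces cis fusion, the chiral bis(oxazoline) ligand selects the alkene face and so sets C6 (the later C3a), and the Z geometry places the silyloxy group endo at C7 (a centre erased in step 7).

Step 7
Reactants: 10 the siloxycyclopropyl ketone; 11 phenyl vinyl sulfone
Product: 14 dimethyl 3α-hydroxy-3β-methyl-7-oxo-2-(phenylsulfonyl)-trans-octahydroindene-5,5-dicarboxylate, via ammonium enolate 12 (not isolated), via sulfonyl carbanion 13 (not isolated)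
Conditions: Bu4N[Ph3SiF2] (TBAT), 11, THF, −78 to −20 °C; AcOH quench at −78 °C
Reagents that add atoms: none
Why: Proposed new method: fluoride removes the silyl group, the cyclopropanolate opens by cleavage of the donor–acceptor bond C3–C7a (the only cleavage that gives a ketone enolate) to the γ-oxo enolate 12, this adds to phenyl vinyl sulfone (bond C7a–C1), and the α-sulfonyl carbanion 13 closes ring C by aldol addition to the acetyl carbonyl that the ring opening has just unmasked (bond C2–C3). The closest known reaction types are the fluoride-induced ring opening of 2-siloxycyclopropyl carbonyl compounds with Michael trapping of the γ-oxo enolate in the same flask, the cyclopentene annulation of enolates with vinylphosphonium salts, and Michael–aldol annulations of sulfone-stabilised carbanions. Ring C closes in a 5-exo-trig mode (carbanion onto C=O), while attack on the ring B ketone would need a four-membered ring. C7a should be set by Michael addition anti to the acetyl substituent on C3a, as in conjugate addition–enolate trapping of cyclohexenones; this trans-diequatorial arrangement is also the more stable one and C7a stays epimerisable α to the ketone. C3 is set in the aldol closure on the chair-locked trans-diequatorial ring B, where the methyl group should take the open position syn to H-3a and the oxygen the position gauche to C4, and reversibility of the sulfonyl-carbanion aldol should let this more stable epimer accumulate before the cold quench. The step needs enolate formation only at C7a and retention of configuration at C3a (both secured because the enolate is born by C–C cleavage in an aprotic medium and is trapped before proton exchange can set in) and closure only onto the acetyl group (secured by ring size); C2 forms as an epimer mixture that step 9 removes.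

Step 8
Reactants: 14 the hydroxy keto sulfone
Product: 16 methyl 3α-hydroxy-3β,7α-dimethyl-2-(phenylsulfonyl)-trans-octahydroindene-5α-carboxylate 5β,7β-carbolactone, via diol diester 15 (not isolated)
Conditions: MeLi, CeCl3, THF, −78 °C to rt; then TsOH (cat.), CH2Cl2, rt
Reagents that add atoms: methyllithium, [Li]C
Why: Organocerium 1,2-addition is selective for the ketone over the hindered malonate esters and is non-basic; attack from the equatorial direction (the axial path is blocked by the β-axial ester on C5 and by H-3a) should give the 7β-axial alkoxide with the 7α-methyl group, and lactonisation of this alkoxide onto the syn-axial ester tells the two esters apart and thereby fixes the spiro centre C5.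

Step 9
Reactants: 16 the lactone ester sulfone
Product: 17 methyl 3α-hydroxy-3β,7α-dimethyl-trans-octahydroindene-5α-carboxylate 5β,7β-carbolactone
Conditions: Na(Hg), Na2HPO4, MeOH–THF, −20 °C
Reagents that add atoms: none
Why: Reductive desulfonylation by electron transfer (C–S cleavage, protonation of the carbanion by methanol) should remove the temporary activating group from C2, and the buffered, cold conditions disfavour β-elimination of the 3-hydroxyl.

Step 10
Reactants: 17 the lactone methyl ester
Product: 18 3α-hydroxy-3β,7α-dimethyl-trans-octahydroindene-5α-carboxylic acid 5β,7β-carbolactone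
Conditions: LiI, EtOAc, reflux; 1 M HCl work-up
Reagents that add atoms: none
Why: SN2 demethylation of the hindered methyl ester by iodide should free the α-carboxyl without touching the lactone, whose alkyl–oxygen carbon is tertiary; no stereocentre is affected.

Step 11
Reactants: 18 the lactone acid; 19 5-methylhexane-2,4-dione
Product: 23 3-acyl-5-methylhexane-2,4-dione (enol form) whose acyl group is the C5α-carbonyl of the 3α-hydroxy-3β,7α-dimethyl-trans-octahydroindene 5β,7β-carbolactone, via bis(trimethylsilyl) derivative 20 (not isolated), via acid chloride 21 (not isolated), via silyl ether 22 (not isolated)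
Conditions: TMSOTf, Et3N, CH2Cl2, 0 °C; (COCl)2, DMF (cat.), 0 °C; then 19, MgCl2, pyridine, CH2Cl2, 0 °C to rt; 1 M HCl, THF
Reagents that add atoms: trimethylsilyl triflate, C[Si](C)(C)OS(=O)(=O)C(F)(F)F (atoms stay only in 20 to 22); oxalyl chloride, ClC(=O)C(Cl)=O (chlorine stays only in 21)
Why: Transient silylation protects the tertiary alcohol, the silyl ester is converted to the acid chloride under neutral conditions, and magnesium-enolate C-acylation of the β-diketone at its central carbon forms the C6′–C5′ bond; only the former free carboxyl can be activated, so the sense of ring A relative to the spiro centre is fixed.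

Step 12
Reactants: 23 the lactone triketone
Product: 24 spiro trione lacking the prenyl groups (3′-unsubstituted; C2′ carbonyl β)
Conditions: LiN(i-Pr)2 (4 equiv), THF, −78 to 0 °C; 1 M HCl work-up
Reagents that add atoms: none
Why: Intramolecular Claisen condensation (Dieckmann type): the kinetic carbanion at the acetyl methyl group of the triketone polyanion should attack the lactone carbonyl in a six-membered closure, the 7β-alkoxide is expelled and the product is held as its stable triketonate; no stereocentre is touched.

Step 13
Reactants: 24 the spiro trione; 25 prenyl bromide (1-bromo-3-methylbut-2-ene), first equivalent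
Product: 27 target, via monoprenyl trione 26 (not isolated)
Conditions: 25 (3 equiv in all), NaOMe (3 equiv), MeOH, 0 °C to rt
Reagents that add atoms: prenyl bromide (second equivalent of 25, consumed by 26), CC(C)=CCBr
Why: Two successive C-alkylations of the enolised β-triketone at C3′, its only remaining C–H carbon, by the allylic bromide (the mono-prenyl compound 26 is deprotonated again in the same flask and takes up the second prenyl group) are the standard way to gem-diprenylate a 2-acylcyclohexane-1,3,5-trione; the tertiary alcohols should not react and no stereocentre of the product is formed or touched.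

Compound list
1 | dimethyl malonate | COC(=O)CC(=O)OC | starting material
2 | methyl vinyl ketone (but-3-en-2-one) | CC(=O)C=C | starting material
3 | dimethyl 2-(3-oxobutyl)malonate | COC(=O)C(CCC(C)=O)C(=O)OC | intermediate
4 | allyl bromoacetate | BrCC(=O)OCC=C | starting material
5 | dimethyl 2-(2-allyloxy-2-oxoethyl)-2-(3-oxobutyl)malonate | COC(=O)C(CC(=O)OCC=C)(CCC(C)=O)C(=O)OC | intermediate
6 | dimethyl 2-(2-allyloxy-2-oxoethyl)-2-[(2Z)-3-(tert-butyldimethylsilyloxy)but-2-enyl]malonate | COC(=O)C(CC(=O)OCC=C)(C/C=C(/C)O[Si](C)(C)C(C)(C)C)C(=O)OC | intermediate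
7 | (5Z)-6-(tert-butyldimethylsilyloxy)-3,3-bis(methoxycarbonyl)hept-5-enoic acid | COC(=O)C(CC(=O)O)(C/C=C(/C)O[Si](C)(C)C(C)(C)C)C(=O)OC | intermediate
8 | isobutyl carbonic mixed anhydride of 7 | COC(=O)C(CC(=O)OC(=O)OCC(C)C)(C/C=C(/C)O[Si](C)(C)C(C)(C)C)C(=O)OC | intermediate (not isolated)
9 | dimethyl 2-(3-diazo-2-oxopropyl)-2-[(2Z)-3-(tert-butyldimethylsilyloxy)but-2-enyl]malonate | COC(=O)C(CC(=O)C=[N+]=[N-])(C/C=C(/C)O[Si](C)(C)C(C)(C)C)C(=O)OC | intermediate
10 | dimethyl (1R,6S,7S)-7-(tert-butyldimethylsilyloxy)-7-methyl-2-oxobicyclo[4.1.0]heptane-4,4-dicarboxylate (cis-fused, silyloxy group endo) | COC(=O)C1(C(=O)OC)C[C@H]2[C@@H](C(=O)C1)[C@@]2(C)O[Si](C)(C)C(C)(C)C | intermediate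
11 | phenyl vinyl sulfone | C=CS(=O)(=O)c1ccccc1 | starting material
12 | tetrabutylammonium enolate of dimethyl 5-acetyl-3-oxocyclohexane-1,1-dicarboxylate (enolate toward C4; C5 configured as C3a of the target) | CCCC[N+](CCCC)(CCCC)CCCC.COC(=O)C1(C(=O)OC)C[C@H](C(C)=O)C=C([O-])C1 | intermediate (not isolated)
13 | tetrabutylammonium α-sulfonyl carbanion of dimethyl trans-5-acetyl-3-oxo-4-[2-(phenylsulfonyl)ethyl]cyclohexane-1,1-dicarboxylate | CCCC[N+](CCCC)(CCCC)CCCC.COC(=O)C1(C(=O)OC)C[C@H](C(C)=O)[C@@H](C[CH-]S(=O)(=O)c2ccccc2)C(=O)C1 | intermediate (not isolated)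
14 | dimethyl 3α-hydroxy-3β-methyl-7-oxo-2-(phenylsulfonyl)-trans-octahydroindene-5,5-dicarboxylate (H-3a β, H-7a α; C2 epimers) | COC(=O)C1(C(=O)OC)C[C@H]2[C@@H](CC(S(=O)(=O)c3ccccc3)[C@@]2(C)O)C(=O)C1 | intermediate
15 | dimethyl 3α,7β-dihydroxy-3β,7α-dimethyl-2-(phenylsulfonyl)-trans-octahydroindene-5,5-dicarboxylate (formed as its 7-alkoxide) | COC(=O)C1(C(=O)OC)C[C@H]2[C@@H](CC(S(=O)(=O)c3ccccc3)[C@@]2(C)O)[C@@](C)(O)C1 | intermediate (not isolated)
16 | methyl 3α-hydroxy-3β,7α-dimethyl-2-(phenylsulfonyl)-trans-octahydroindene-5α-carboxylate 5β,7β-carbolactone | O=C1[C@]2(C[C@H]3[C@@H](CC(S(=O)(=O)c4ccccc4)[C@@]3(C)O)[C@@](C)(O1)C2)C(=O)OC | intermediate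
17 | methyl 3α-hydroxy-3β,7α-dimethyl-trans-octahydroindene-5α-carboxylate 5β,7β-carbolactone | O=C1[C@]2(C[C@H]3[C@@H](CC[C@@]3(C)O)[C@@](C)(O1)C2)C(=O)OC | intermediate
18 | 3α-hydroxy-3β,7α-dimethyl-trans-octahydroindene-5α-carboxylic acid 5β,7β-carbolactone | O=C1[C@]2(C[C@H]3[C@@H](CC[C@@]3(C)O)[C@@](C)(O1)C2)C(=O)O | intermediate
19 | 5-methylhexane-2,4-dione | CC(=O)CC(=O)C(C)C | starting material
20 | trimethylsilyl ester and 3-O-trimethylsilyl ether of 18 | O=C1[C@]2(C[C@H]3[C@@H](CC[C@@]3(C)O[Si](C)(C)C)[C@@](C)(O1)C2)C(=O)O[Si](C)(C)C | intermediate (not isolated)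
21 | acid chloride of 18 as its 3-O-trimethylsilyl ether | O=C1[C@]2(C[C@H]3[C@@H](CC[C@@]3(C)O[Si](C)(C)C)[C@@](C)(O1)C2)C(Cl)=O | intermediate (not isolated)
22 | 3-O-trimethylsilyl ether of 23 | O=C1[C@]2(C[C@H]3[C@@H](CC[C@@]3(C)O[Si](C)(C)C)[C@@](C)(O1)C2)C(=O)C(C(C)=O)=C(O)C(C)C | intermediate (not isolated)
23 | lactone triketone: 3-acyl-5-methylhexane-2,4-dione (enol form), acyl = C5α-carbonyl of the 3α-hydroxy-3β,7α-dimethyl-trans-octahydroindene 5β,7β-carbolactone | O=C1[C@]2(C[C@H]3[C@@H](CC[C@@]3(C)O)[C@@](C)(O1)C2)C(=O)C(C(C)=O)=C(O)C(C)C | intermediate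
24 | spiro trione without prenyl groups: 3α,7β-dihydroxy-3β,7α-dimethyl-trans-hydrindane spiro-fused at C5 to 4′-hydroxy-5′-(2-methylpropanoyl)cyclohex-4′-ene-2′,6′-dione (C3′ = CH2; H-3a β, H-7a α, C2′ carbonyl β) | C1C(=O)[C@]2(C[C@H]3[C@@H](CC[C@@]3(C)O)[C@@](C)(O)C2)C(=O)C(C(=O)C(C)C)=C1O | intermediate
25 | prenyl bromide (1-bromo-3-methylbut-2-ene) | CC(C)=CCBr | starting material
26 | monoprenyl trione: 3′-(3-methylbut-2-enyl) derivative of 24 (C3′ enolisable and drawn in the keto form without a defined configuration; present as its sodium enolate) | CC(C)=CCC1C(=O)[C@]2(C[C@H]3[C@@H](CC[C@@]3(C)O)[C@@](C)(O)C2)C(=O)C(C(=O)C(C)C)=C1O | intermediate (not isolated)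
27 | target (hydrindane locants 3R,3aS,5R,7S,7aR; 3α-OH, 3β-CH3, 7β-OH, 7α-CH3, H-3a β, H-7a α, C2′ carbonyl β) | CC(C)=CCC1(CC=C(C)C)C(=O)[C@]2(C[C@H]3[C@@H](CC[C@@]3(C)O)[C@@](C)(O)C2)C(=O)C(C(=O)C(C)C)=C1O | target

Total step count: 13. Longest linear sequence: 13 steps (from 1 to 27; 2, 4, 11, 19 and 25 are bought).

Steps most likely to fail

Step 7 (proposed new method). The sulfonyl carbanion may be quenched by proton transfer from a ketone α-position before it closes, the aldolate may revert by retro-aldol, the Michael addition may occur syn to the acetyl group and lead to a cis ring fusion, or proton exchange α to the acetyl group may erode the configuration at C3a.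

Step 6. Face discrimination by the copper carbenoid may be insufficient, so that 10 is formed with low enantiomeric purity. The fallback sets out from 9: cyclopropanation with the achiral catalyst Rh2(OAc)4 in CH2Cl2 should give racemic dimethyl 7-(tert-butyldimethylsilyloxy)-7-methyl-2-oxobicyclo[4.1.0]heptane-4,4-dicarboxylate F1, which is resolved by preparative chromatography on a chiral stationary phase; the (1R,6S) enantiomer comes back to the route at 10.

Step 13. O-alkylation of the enolised triketone and stalling at the mono-prenyl stage, before the second alkylation at the hindered carbon, may compete with gem-dialkylation. The fallback sets out from 24: palladium-catalysed C-allylation (Pd(PPh3)4, allyl methyl carbonate in excess, THF; Tsuji–Trost reaction, which is C-selective for β-triketones) should give the 3′,3′-diallyl analogue of the target, F2, and double cross-metathesis with 2-methylbut-2-ene (second-generation Grubbs catalyst, (H2IMes)(PCy3)Cl2Ru=CHPh, CH2Cl2, 40 °C) turns both allyl groups into prenyl groups and comes back to the route at 27.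

Further compounds
F1 | step 6 | racemic dimethyl 7-(tert-butyldimethylsilyloxy)-7-methyl-2-oxobicyclo[4.1.0]heptane-4,4-dicarboxylate | COC(=O)C1(C(=O)OC)CC2C(C(=O)C1)C2(C)O[Si](C)(C)C(C)(C)C
F2 | step 13 | 3′,3′-diallyl analogue of the target | C=CCC1(CC=C)C(=O)[C@]2(C[C@H]3[C@@H](CC[C@@]3(C)O)[C@@](C)(O)C2)C(=O)C(C(=O)C(C)C)=C1O
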